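The readings come from a simulation from invented constants, and the scatter is random.

Thursday's run has the charges of amber and teal, so read both from it.

| flask | substrate | free catalyst | added ligand | remark | time |
|---|---|---|---|---|---|
| Thursday's | 46 mM | 0.55 mM | 1.2 mM | run made earlier |  |
| Monday's | 46 mM | 0.28 mM | 1.2 mM | run made earlier |  |
| amber | 46 mM | 0.55 mM | 1.2 mM | everything together in a closed stirred flask, run for 6.0 h | 6.0 h |
| grey | 46 mM | 0.55 mM | 1.2 mM | a single well-mixed tank run continuously and read at steady state, 6.0 h in it on average |  |
| teal | 46 mM (fed, over 4.80 h) | 0.55 mM | 1.2 mM | all but substrate at the start; substrate goes in evenly over 4.80 h, the run ends at 6.0 h | 6.0 h |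

- Thursday's (time / h: intermediate / %, product / %, substrate / %): 0.500: 70, 16, 17; 1.50: 62, 36, 2; 3.00: 45, 54, 2; 4.00: 40, 62, 0; 6.00: 29, 72, 1
- Monday's (time / min: intermediate / %, product / %, substrate / %): 20.0: 64, 3, 34; 40.0: 79, 9, 7; 60.0: 81, 18, 4; 80.0: 80, 18, 0; 120: 75, 23, 0

(readings scatter by 1.5 percentage points)

- the set-up with the highest amount of intermediate at the outlet or at the end, in percent of the substrate put in ("none" if the first two lie within 2 percentage points) (amber / grey / teal / none)
- amount of intermediate at the outlet or at the end, in percent of the substrate put in, amber
- amount of intermediate at the outlet or at the end, in percent of the substrate put in, grey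
- amount of intermediate at the outlet or at the end, in percent of the substrate put in, teal

- the stated concentrations are those of everything mixed, before any reaction; amounts are the same in each set-up
- the feed brings no volume worth counting
- the earlier runs were made in a closed, stirred flask

Begin with teal. Its dose enters evenly, so a portion stands on average 3.60 h before the end: call this the mean wait w. Treat the loss of intermediate as a correction to the dose: estimate the share kept at the end of teal as exp(-k w), with k a pseudo-first-order constant for intermediate going to product.

Now test which numbers matter. Thursday's substrate reading at 0.500 h gives a constant of 3.54 /h, so a delay of 0.282 h, shorter than w. Read k where Thursday's substrate is down to 2 %, from the intermediate readings at 1.50 h and 6.00 h: 0.169 /h. This gives teal 54.5 %. Taking the delay off w moves that by about 2.6 percentage points; putting k at 0.0845 /h moves it by 19 points, which is more. So know k well. Amber repeats Thursday's recipe, so expect its last reading, 29 %. Amber and grey both hold their contents 6.0 h, grey on average, longer than teal's w, so expect teal first.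

The forecast names teal, with amber 30 %, grey 45 % and teal 48 %: “Teal is narrowly best, but this is uncertain”. My figure for teal is higher.

The flask gives teal first, with amber 27.2 %, grey 38.7 % and teal 55.7 %.

    substrate → intermediate (k = 9.30 × 10⁻⁴ /s)
    free catalyst + intermediate → free catalyst + product (k = 0.540 /M/s)
    free catalyst → spent catalyst (k = 2.70 × 10⁻⁵ /s)
    free catalyst + added ligand ⇌ idle complex (K = 5000 /M, k = 0.450 /M/s)

Teal ended 1.2 points above the 54.5 % reckoned from w. Take the neighbour, teal with 0.22 mM of free catalyst and the same w of 3.60 h. Monday's readings at 60.0 min and 120 min give a reading of k of 0.0770 /h at 0.28 mM. Scaled in proportion to the catalyst charged, k is estimated at 0.0605 /h, and exp(-k w) gives 80.4 %. The neighbour ends with 81.4 % intermediate and 18.4 % product.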